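I began from the constants, and they showed me a fork.

    Q + D.Q → Q.D.Q (k1 = 0.023 M⁻¹ min⁻¹)
    D + Q.D.Q → Z (k2 = 0.0096 M⁻¹ min⁻¹)
    D → L (k3 = 0.0033 min⁻¹)
    X ⇌ Q.D.Q, rate k4*(cs4 - [Q.D.Q]) while solid is left; crystals form when [Q.D.Q] > cs4 (cs4 = 20 mM, k4 = 0.10 min⁻¹)
    D + Q → D.Q (k5 = 0.029 M⁻¹ min⁻¹)

| flask | D | Q | time | remark |
|---|---|---|---|---|
| Monday's | 0.050 M | 0.0650 M (fed, over 30 h) | 40 h | all else is in the flask from the start; the feed brings no volume worth counting |
| Sunday's | 0.050 M | 0.0650 M | 40 h | everything together at the start |
| Wednesday's | 0.050 M (fed, over 30 h) | 0.0650 M | 40 h | all else is in the flask from the start; the feed brings no volume worth counting |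

- the flask that comes out highest in amount of Q.D.Q, in percent of the D charged, or "all alike" when all lie within 1.5 percentage points (Monday's / Sunday's / Wednesday's / all alike)
- Q.D.Q at the end, in percent of the D charged, Monday's
- Q.D.Q at the end, in percent of the D charged, Sunday's
- Q.D.Q at the end, in percent of the D charged, Wednesday's

- percent here means D units held: one Z counts as two
- what is said of Q.D.Q includes X
- X is a solid; its amount is given per volume of the solution
- run time (Monday's): 40 h

I followed one molecule of D. It can decay to L, with constant 0.0033 min⁻¹. Or it can meet Q and become D.Q, with a pseudo-first-order constant that is the second-order constant times Q. At the whole Q charge that constant is 0.00188 min⁻¹, so decay is the faster road. I set the step to Z aside. The chance of the Q road is its constant over the sum of both, and at the whole charge it came to 36.4%. I called this the fork share, the fraction of D that goes to D.Q and not to L.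

I then asked what fraction of the Q charge D meets. In Monday's flask, D lives 5.05 h on average against decay alone, and by then the feed has brought 0.168 of the charge.

| Flask | Fraction of Q charge met | Fork share |
|---|---|---|
| Sunday's | 1 | 36.4% |
| Wednesday's | 1 | 36.4% |
| Monday's | 0.168 | 8.77% |

I read the last row first. Monday's share is lower, so I put that flask last. The first two rows are equal, and Q falls as it is used, so I took 36.4% as an upper mark for both.

The finishing step parted them. In Sunday's flask, D.Q has a half-life of 7.7 h by the step to Q.D.Q alone, with Q as charged, and the run lasts 5.18 of those. Wednesday's flask has the same Q charge, so I used the same half-life there; its last D arrives with 10.0 h to go, which is 1.29 of them. So I ranked Sunday's first, then Wednesday's, then Monday's.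

The forecast said Sunday's, with 28% for Sunday's, 23.5% for Wednesday's and 7% for Monday's. Its ground was that “the best flask is the one with the most Q present while D is still there”. Those figures are its own, and my mark for Sunday's flask stood above its number.

Sunday's ended at 27.6%, Wednesday's at 21.3% and Monday's at 5.91%, so Sunday's stood highest, as the forecast said. Sunday's flask held 67.3% as L at 40.0 h. I then put 0.26 M of Q into the same reckoning for the neighbour of Sunday's flask. With Q as charged, the share at the start rose to 69.6%. That flask ended with 74.2% of its Q charge left and 32.3% as L.

The constants used here are those of an exercise; the flask was simulated.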